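**Retrosynthetic overview**
1. Presumed biogenesis: FPP → germacrene A (C6–C7 closure by the distal isopropylidene, loss of H-12) → C12 oxidation and lactonisation onto O6 → C1–C5 closure and C4–C5 scission to the 4,5-seco-guaiane (xanthane) 1(5)-ene → 1,5-epoxide → trans-diol → angeloylation.
2. Target ⇐ 1β,5α-diol (angeloylation, CO2-mediated hydration of the C2≡C3 alkyne, desilylation) ⇐ α-epoxidation of the 1(5)-ene of an enyne lactone and opening at C1.
3. Lactone ring (formed second): C12 of the isopropenyl group is oxidised and closed onto O6; C7 and C11 are then set by butenolide formation and hydride addition from the H6 face.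
4. Seven-membered ring (formed first): carbonyl-ene closure of C6–C7 in an open 4,5-seco enynal, the isopropylidene attacking C6 with loss of a C12–H; C1–C5 is already in the chain, so C4–C5 is never made.
5. Enynal ⇐ palladium-catalysed syn-hydroalkynylation of a citronellal-derived ynoate (sets C10) with silylated (R)-but-3-yn-2-ol (sets C4).

Assumption: atoms carry the xanthane numbering of the target (ring C1, C5–C10; side chain C2–C4, C15; lactone C11–C13; C14 on C10), β is the ring face of C14, O6 and C11 in the target, and TBSO = tert-butyldimethylsilyloxy.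

**Step 1**
Reactants: 1 (S)-citronellal
Product: 2 (3S)-3,7-dimethyloct-6-en-1-yne
Conditions: C4F9SO2F (1.2 equiv), P2-Et phosphazene base EtN=P(NMe2)2N=P(NMe2)3 (2.5 equiv), DMF, 0 °C → rt
Reagents that add atoms: none
Why: One-pot aldehyde-to-alkyne dehydration (enol nonaflate formation, then base-induced elimination of nonaflate); the C10 stereocenter is β to the carbonyl and is not involved.

**Step 2**
Reactants: 2 (3S)-3,7-dimethyloct-6-en-1-yne
Product: 3 ethyl (4S)-4,8-dimethylnon-7-en-2-ynoate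
Conditions: n-BuLi, THF, −78 °C; ClCO2Et, −78 → 0 °C
Reagents that add atoms: ethyl chloroformate, CCOC(Cl)=O
Why: Deprotonation of the terminal alkyne and C-acylation with a chloroformate (alkynyllithium acylation) installs C6 at the ester level.

**Step 3**
Reactants: 4 (R)-but-3-yn-2-ol
Product: 5 (R)-tert-butyl(but-3-yn-2-yloxy)dimethylsilane
Conditions: TBSCl, imidazole, DMF, rt
Reagents that add atoms: tert-butyldimethylsilyl chloride, CC(C)(C)[Si](C)(C)Cl
Why: Standard silylation; it masks the C4 hydroxyl (chiral-pool stereocenter) so that only O5 is acylated in step 13.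

**Step 4**
Reactants: 3 ethyl (4S)-4,8-dimethylnon-7-en-2-ynoate; 5 (R)-tert-butyl(but-3-yn-2-yloxy)dimethylsilane
Product: 6 ethyl (2E,4S)-3-[(3R)-3-(TBSO)but-1-yn-1-yl]-4,8-dimethylnona-2,7-dienoate
Conditions: Pd(OAc)2 (3 mol %), tris(2,6-dimethoxyphenyl)phosphine (3 mol %), THF, rt
Reagents that add atoms: none
Why: Trost alkyne–ynoate coupling: syn addition of the alkyne C–H across the ynoate puts the alkynyl group on C1 cis to H5, so the ester carbon C6 is cis to C10, the geometry needed for ring closure.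

**Step 5**
Reactants: 6 ethyl (2E,4S)-3-[(3R)-3-(TBSO)but-1-yn-1-yl]-4,8-dimethylnona-2,7-dienoate
Product: 7 (2E,4S)-3-[(3R)-3-(TBSO)but-1-yn-1-yl]-4,8-dimethylnona-2,7-dien-1-ol
Conditions: i-Bu2AlH (2.2 equiv), CH2Cl2, −78 °C; Rochelle-salt work-up
Reagents that add atoms: none
Why: 1,2-Reduction of the conjugated ester to the allylic alcohol by an aluminium hydride, without touching the enyne or silyl ether.

**Step 6**
Reactants: 7 (2E,4S)-3-[(3R)-3-(TBSO)but-1-yn-1-yl]-4,8-dimethylnona-2,7-dien-1-ol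
Product: 8 (2E,4S)-3-[(3R)-3-(TBSO)but-1-yn-1-yl]-4,8-dimethylnona-2,7-dienal
Conditions: activated MnO2 (excess), CH2Cl2, rt
Reagents that add atoms: none
Why: Chemoselective allylic alcohol oxidation with MnO2 gives the enal without double-bond isomerisation.

**Step 7**
Reactants: 8 (2E,4S)-3-[(3R)-3-(TBSO)but-1-yn-1-yl]-4,8-dimethylnona-2,7-dienal
Product: 9 (1S,4S,7R)-3-[(3R)-3-(TBSO)but-1-yn-1-yl]-4-methyl-7-(prop-1-en-2-yl)cyclohept-2-en-1-ol (6β-OH; 7α-isopropenyl; 10β-methyl)
Conditions: Me2AlCl (1.5 equiv), CH2Cl2, −78 → −30 °C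
Reagents that add atoms: none
Why: Proposed new method: Lewis-acid-promoted intramolecular carbonyl-ene (Prins-type) closure of a seven-membered ring from a conjugated enynal (closest precedent: citronellal → isopulegol and Me2AlCl-promoted ene closures of olefinic aldehydes). The isopropylidene attacks C6 and a C12–H passes to oxygen, as in the FPP → germacrene A cyclisation; with the C10 methyl pseudo-equatorial (avoiding allylic strain with the cis C6) the tether reaches one face of the s-trans enal, so O6 should come out cis to the C10 methyl (β), with the C7 isopropenyl trans to O6 (C7 is corrected in steps 10 and 11).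

**Step 8**
Reactants: 9 cycloheptenol (as named in step 7)
Product: 11 (1R,4S,7R)-3-[(3R)-3-(TBSO)but-1-yn-1-yl]-7-(1-hydroxypropan-2-yl)-4-methylcyclohept-2-en-1-ol (C11 epimers), via bis-boryl adduct 10 (not isolated)
Conditions: 9-BBN (2.5 equiv), THF, 0 °C → rt; then NaOH, H2O2, 0 °C
Reagents that add atoms: hydrogen peroxide, OO; 9-borabicyclo[3.3.1]nonane, B1C2CCCC1CCC2 (boron stays in 10 only)
Why: Anti-Markovnikov hydroboration–oxidation; 9-BBN reacts with the 1,1-disubstituted alkene far faster than with the trisubstituted enyne alkene or the internal alkyne, and the C11 configuration does not matter because it is erased in step 10.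

**Step 9**
Reactants: 11 diol (as named in step 8)
Product: 13 (3RS,3aR,6S,8aR)-7-[(3R)-3-(TBSO)but-1-yn-1-yl]-3,6-dimethyl-3,3a,4,5,6,8a-hexahydro-2H-cyclohepta[b]furan-2-one (trans-fused; 6αH; 7βH), via lactol 12 (not isolated)
Conditions: TEMPO (20 mol %), PhI(OAc)2 (2.5 equiv), CH2Cl2, rt
Reagents that add atoms: none
Why: Oxoammonium oxidation takes the primary alcohol to the aldehyde, which closes onto O6 as the lactol and is oxidised to the γ-lactone (C12 oxidation then lactonisation onto O6, as in germacrene A acid → costunolide); C6 keeps its configuration.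

**Step 10**
Reactants: 13 trans-fused lactone (as named in step 9)
Product: 15 (6S,8aS)-7-[(3R)-3-(TBSO)but-1-yn-1-yl]-3,6-dimethyl-4,5,6,8a-tetrahydro-2H-cyclohepta[b]furan-2-one (7(11)-butenolide), via bromolactone 14 (not isolated)
Conditions: LiN(i-Pr)2 (1.2 equiv), THF, −78 °C; N-bromosuccinimide; then DBU, −78 °C → rt
Reagents that add atoms: N-bromosuccinimide, O=C1CCC(=O)N1Br (bromine, in 14 only)
Why: Enolate α-bromination (bromine enters anti to the axial H7 of the trans-fused lactone) and anti E2 loss of HBr across C11–C7 give the conjugated butenolide, which removes the wrong C7 center.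

**Step 11**
Reactants: 15 butenolide (as named in step 10)
Product: 16 (3R,3aS,6S,8aR)-7-[(3R)-3-(TBSO)but-1-yn-1-yl]-3,6-dimethyl-3,3a,4,5,6,8a-hexahydro-2H-cyclohepta[b]furan-2-one (cis-fused; 6αH; 7αH; 11αH)
Conditions: Cu(OAc)2 (5 mol %), 1,2-bis(diphenylphosphino)benzene (5 mol %), HSiMe(OEt)2 (2 equiv), t-BuOH (2 equiv), toluene, rt
Reagents that add atoms: none
Why: Copper hydride conjugate reduction: hydride adds to C7 on the face of H6 (anti to C5), giving the cis ring fusion, and the copper enolate is protonated at C11 from the convex face, so H6, H7 and H11 all end up α.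

**Step 12**
Reactants: 16 cis-fused enyne lactone (as named in step 11)
Product: 18 (3R,3aS,6S,7R,8S,8aR)-7,8-dihydroxy-7-[(3R)-3-(TBSO)but-1-yn-1-yl]-3,6-dimethyloctahydro-2H-cyclohepta[b]furan-2-one (1β-OH; 5α-OH), via epoxide 17 (not isolated)
Conditions: mCPBA, CH2Cl2/aq NaHCO3, 0 °C; then HClO4 (5 mol %), THF–H2O 4:1, 0 °C
Reagents that add atoms: m-chloroperbenzoic acid, OOC(=O)c1cccc(Cl)c1; water, O
Why: Prilezhaev epoxidation occurs on the α face (anti to the allylic O6 and C10 methyl, both β), and acid-catalysed hydrolysis opens the epoxide at the tertiary propargylic C1 with inversion, giving the 1β,5α-trans-diol (the 1(5)-ene → epoxide → trans-diol sequence of the presumed biogenesis).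

**Step 13**
Reactants: 18 diol (as named in step 12); 19 angelic acid
Product: 21 (3R,3aS,6S,7R,8S,8aR)-7-hydroxy-7-[(3R)-3-(TBSO)but-1-yn-1-yl]-3,6-dimethyl-2-oxooctahydro-2H-cyclohepta[b]furan-8-yl (2Z)-2-methylbut-2-enoate, via mixed anhydride 20 (not isolated)
Conditions: 19, 2,4,6-Cl3C6H2COCl, Et3N, toluene, rt; then 18, toluene, 80 °C
Reagents that add atoms: 2,4,6-trichlorobenzoyl chloride, O=C(Cl)c1c(Cl)cc(Cl)cc1Cl (in 20 only)
Why: Yamaguchi mixed-anhydride esterification acylates the only secondary hydroxyl (O5; O1 is tertiary, O4 is silylated) and is the usual way to transfer an angeloyl group with little Z→E isomerisation.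

**Step 14**
Reactants: 21 angelate (as named in step 13)
Product: 24 target (3R,3aS,6S,7S,8S,8aR)-7-hydroxy-7-[(3R)-3-hydroxybutanoyl]-3,6-dimethyl-2-oxooctahydro-2H-cyclohepta[b]furan-8-yl (2Z)-2-methylbut-2-enoate, via cyclic carbonate 22 (not isolated), via silyl ketol 23 (not isolated)
Conditions: AgOAc (10 mol %), DBU (20 mol %), CO2 (10 bar), MeCN, rt; then H2O, rt; then aq HF (48 %), 0 °C
Reagents that add atoms: carbon dioxide, O=C=O (taken up in 22, released again); water, O
Why: Silver-catalysed carboxylative cyclisation of the tertiary propargylic alcohol (5-exo-dig attack of the O1 carbonate on C2) and hydrolysis of the enol carbonate put the carbonyl at C2 only (CO2-mediated hydration of propargylic alcohols to α-hydroxy ketones); HF in acetonitrile then removes the silyl group without harming the angelate, ketol or lactone.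

**Compound list**
1 | (S)-citronellal, (3S)-3,7-dimethyloct-6-enal | C[C@@H](CCC=C(C)C)CC=O | starting material
2 | (3S)-3,7-dimethyloct-6-en-1-yne | C#C[C@@H](C)CCC=C(C)C | intermediate
3 | ethyl (4S)-4,8-dimethylnon-7-en-2-ynoate | CCOC(=O)C#C[C@@H](C)CCC=C(C)C | intermediate
4 | (R)-but-3-yn-2-ol | C#C[C@@H](C)O | starting material
5 | (R)-tert-butyl(but-3-yn-2-yloxy)dimethylsilane | C#C[C@@H](C)O[Si](C)(C)C(C)(C)C | intermediate
6 | ethyl (2E,4S)-3-[(3R)-3-(TBSO)but-1-yn-1-yl]-4,8-dimethylnona-2,7-dienoate | CCOC(=O)/C=C(/C#C[C@@H](C)O[Si](C)(C)C(C)(C)C)[C@@H](C)CCC=C(C)C | intermediate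
7 | (2E,4S)-3-[(3R)-3-(TBSO)but-1-yn-1-yl]-4,8-dimethylnona-2,7-dien-1-ol | OC/C=C(/C#C[C@@H](C)O[Si](C)(C)C(C)(C)C)[C@@H](C)CCC=C(C)C | intermediate
8 | (2E,4S)-3-[(3R)-3-(TBSO)but-1-yn-1-yl]-4,8-dimethylnona-2,7-dienal | O=C/C=C(/C#C[C@@H](C)O[Si](C)(C)C(C)(C)C)[C@@H](C)CCC=C(C)C | intermediate
9 | (1S,4S,7R)-3-[(3R)-3-(TBSO)but-1-yn-1-yl]-4-methyl-7-(prop-1-en-2-yl)cyclohept-2-en-1-ol | O[C@H]1C=C(C#C[C@@H](C)O[Si](C)(C)C(C)(C)C)[C@@H](C)CC[C@@H]1C(C)=C | intermediate
10 | bis-boryl adduct of 9 (O6–B and C12–B, both 9-borabicyclo[3.3.1]nonan-9-yl; C11 epimers) | B1(O[C@H]2C=C(C#C[C@@H](C)O[Si](C)(C)C(C)(C)C)[C@@H](C)CC[C@@H]2C(C)CB3C4CCCC3CCC4)C5CCCC1CCC5 | intermediate (not isolated)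
11 | (1R,4S,7R)-3-[(3R)-3-(TBSO)but-1-yn-1-yl]-7-(1-hydroxypropan-2-yl)-4-methylcyclohept-2-en-1-ol (C11 epimers) | O[C@H]1C=C(C#C[C@@H](C)O[Si](C)(C)C(C)(C)C)[C@@H](C)CC[C@@H]1C(C)CO | intermediate
12 | lactol of 13 (C12 hemiacetal; trans-fused; C11 and C12 epimers) | OC1O[C@H]2C=C(C#C[C@@H](C)O[Si](C)(C)C(C)(C)C)[C@@H](C)CC[C@@H]2C1C | intermediate (not isolated)
13 | (3RS,3aR,6S,8aR)-7-[(3R)-3-(TBSO)but-1-yn-1-yl]-3,6-dimethyl-3,3a,4,5,6,8a-hexahydro-2H-cyclohepta[b]furan-2-one (trans-fused) | O=C1O[C@H]2C=C(C#C[C@@H](C)O[Si](C)(C)C(C)(C)C)[C@@H](C)CC[C@@H]2C1C | intermediate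
14 | 11-bromo derivative of 13 (3-bromo-3-methyl lactone) | O=C1O[C@H]2C=C(C#C[C@@H](C)O[Si](C)(C)C(C)(C)C)[C@@H](C)CC[C@@H]2C1(C)Br | intermediate (not isolated)
15 | (6S,8aS)-7-[(3R)-3-(TBSO)but-1-yn-1-yl]-3,6-dimethyl-4,5,6,8a-tetrahydro-2H-cyclohepta[b]furan-2-one | O=C1O[C@H]2C=C(C#C[C@@H](C)O[Si](C)(C)C(C)(C)C)[C@@H](C)CCC2=C1C | intermediate
16 | (3R,3aS,6S,8aR)-7-[(3R)-3-(TBSO)but-1-yn-1-yl]-3,6-dimethyl-3,3a,4,5,6,8a-hexahydro-2H-cyclohepta[b]furan-2-one (cis-fused) | O=C1O[C@H]2C=C(C#C[C@@H](C)O[Si](C)(C)C(C)(C)C)[C@@H](C)CC[C@H]2[C@H]1C | intermediate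
17 | 1α,5α-epoxide of 16 | O=C1O[C@H]2[C@@H]3O[C@]3(C#C[C@@H](C)O[Si](C)(C)C(C)(C)C)[C@@H](C)CC[C@H]2[C@H]1C | intermediate (not isolated)
18 | (3R,3aS,6S,7R,8S,8aR)-7,8-dihydroxy-7-[(3R)-3-(TBSO)but-1-yn-1-yl]-3,6-dimethyloctahydro-2H-cyclohepta[b]furan-2-one | O=C1O[C@H]2[C@H](O)[C@](O)(C#C[C@@H](C)O[Si](C)(C)C(C)(C)C)[C@@H](C)CC[C@H]2[C@H]1C | intermediate
19 | angelic acid, (2Z)-2-methylbut-2-enoic acid | C/C=C(/C)C(=O)O | starting material
20 | angelic 2,4,6-trichlorobenzoic anhydride | C/C=C(/C)C(=O)OC(=O)c1c(Cl)cc(Cl)cc1Cl | intermediate (not isolated)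
21 | (3R,3aS,6S,7R,8S,8aR)-7-hydroxy-7-[(3R)-3-(TBSO)but-1-yn-1-yl]-3,6-dimethyl-2-oxooctahydro-2H-cyclohepta[b]furan-8-yl (2Z)-2-methylbut-2-enoate | O=C1O[C@H]2[C@H](OC(=O)/C(C)=C\C)[C@](O)(C#C[C@@H](C)O[Si](C)(C)C(C)(C)C)[C@@H](C)CC[C@H]2[C@H]1C | intermediate
22 | spiro cyclic carbonate of 21 (O1–C(=O)–O–C2, Z-alkylidene C2=C3) | O=C1O[C@H]2[C@H](OC(=O)/C(C)=C\C)[C@@]3(OC(=O)O/C3=C\[C@@H](C)O[Si](C)(C)C(C)(C)C)[C@@H](C)CC[C@H]2[C@H]1C | intermediate (not isolated)
23 | (3R,3aS,6S,7S,8S,8aR)-7-[(3R)-3-(TBSO)butanoyl]-7-hydroxy-3,6-dimethyl-2-oxooctahydro-2H-cyclohepta[b]furan-8-yl (2Z)-2-methylbut-2-enoate | O=C1O[C@H]2[C@H](OC(=O)/C(C)=C\C)[C@](O)(C(=O)C[C@@H](C)O[Si](C)(C)C(C)(C)C)[C@@H](C)CC[C@H]2[C@H]1C | intermediate (not isolated)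
24 | CNP0321985.1, (3R,3aS,6S,7S,8S,8aR)-7-hydroxy-7-[(3R)-3-hydroxybutanoyl]-3,6-dimethyl-2-oxooctahydro-2H-cyclohepta[b]furan-8-yl (2Z)-2-methylbut-2-enoate | C/C=C(/C)C(=O)O[C@H]1[C@@H]2OC(=O)[C@H](C)[C@@H]2CC[C@H](C)[C@@]1(O)C(=O)C[C@@H](C)O | target

**Totals**
Total steps: 14. Longest linear sequence: 13 steps (1, 2, 4–14) from (S)-citronellal.

**Three steps most likely to fail**

Step 7 (ene ring closure). The isopropylidene may instead add in a conjugate sense to C1 (five-membered ring), the seven-membered closure may be slow, and the O6/C10 selectivity rests only on a conformational preference of perhaps 3–10:1. Fallback, setting out from 8: oxidise the (E)-methyl of the isopropylidene with SeO2/t-BuOOH to the hydroxy enal (2E,4S,7E)-3-[(3R)-3-(TBSO)but-1-yn-1-yl]-9-hydroxy-4,8-dimethylnona-2,7-dienal F1, convert it with CBr4/PPh3 into the allylic bromide (2E,4S,7E)-9-bromo-3-[(3R)-3-(TBSO)but-1-yn-1-yl]-4,8-dimethylnona-2,7-dienal F2, and close the ring with CrCl2 in THF by an intramolecular Nozaki–Hiyama allylation. The allylchromium adds only 1,2 to the aldehyde through C7 and regenerates the isopropenyl group, so the fallback comes back to the route at 9.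

Step 10 (bromination/elimination to the butenolide). Elimination may go toward the methyl group (α-methylene lactone), and DBU may epimerise the doubly allylic C6 of 15. Fallback, setting out from 9: hydroxylate the isopropenyl methyl with SeO2/t-BuOOH to the allylic diol (1S,4S,7R)-3-[(3R)-3-(TBSO)but-1-yn-1-yl]-7-(3-hydroxyprop-1-en-2-yl)-4-methylcyclohept-2-en-1-ol F3, oxidise with TEMPO/PhI(OAc)2 to the trans-fused α-methylene lactone (3aR,6S,8aR)-7-[(3R)-3-(TBSO)but-1-yn-1-yl]-6-methyl-3-methylidene-3,3a,4,5,6,8a-hexahydro-2H-cyclohepta[b]furan-2-one F4 (the costunolide oxidation pattern), and move the exocyclic double bond into the ring with RhCl3·3H2O in ethanol at 70 °C (metal hydride addition–elimination, base-free). This comes back to the route at 15.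

Step 14 (alkyne hydration/desilylation). The hindered internal alkyne may cyclise slowly, and DBU/CO2 in the presence of the angelate risks Z→E isomerisation or acyl migration. Fallback, setting out from 18: run the AgOAc/DBU/CO2 carboxylative cyclisation before the acylation to give the cyclic carbonate alcohol (1β,5α)-5-hydroxy spiro carbonate F5, in which O1 is tied up and C2 is masked as an enol carbonate so that no free β-hydroxy ketone is ever exposed to base. Then angeloylate O5 under the step 13 conditions. This comes back to the route at 22, now an isolated compound, which is hydrolysed and desilylated as in step 14.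

**Further compounds**
F1 | step 7 | (2E,4S,7E)-3-[(3R)-3-(TBSO)but-1-yn-1-yl]-9-hydroxy-4,8-dimethylnona-2,7-dienal | O=C/C=C(/C#C[C@@H](C)O[Si](C)(C)C(C)(C)C)[C@@H](C)CC/C=C(\C)CO
F2 | step 7 | (2E,4S,7E)-9-bromo-3-[(3R)-3-(TBSO)but-1-yn-1-yl]-4,8-dimethylnona-2,7-dienal | O=C/C=C(/C#C[C@@H](C)O[Si](C)(C)C(C)(C)C)[C@@H](C)CC/C=C(\C)CBr
F3 | step 10 | (1S,4S,7R)-3-[(3R)-3-(TBSO)but-1-yn-1-yl]-7-(3-hydroxyprop-1-en-2-yl)-4-methylcyclohept-2-en-1-ol | O[C@H]1C=C(C#C[C@@H](C)O[Si](C)(C)C(C)(C)C)[C@@H](C)CC[C@@H]1C(=C)CO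
F4 | step 10 | (3aR,6S,8aR)-7-[(3R)-3-(TBSO)but-1-yn-1-yl]-6-methyl-3-methylidene-3,3a,4,5,6,8a-hexahydro-2H-cyclohepta[b]furan-2-one | O=C1O[C@H]2C=C(C#C[C@@H](C)O[Si](C)(C)C(C)(C)C)[C@@H](C)CC[C@@H]2C1=C
F5 | step 14 | spiro cyclic carbonate of diol 18 with free 5α-hydroxyl (O1–C(=O)–O–C2, Z-alkylidene C2=C3) | O=C1O[C@H]2[C@H](O)[C@@]3(OC(=O)O/C3=C\[C@@H](C)O[Si](C)(C)C(C)(C)C)[C@@H](C)CC[C@H]2[C@H]1C
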